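## The problem

Compound 17 is a 3-aryloxycoumarin. Benzo ring A (C4a to C8a) carries a methoxy group at C6 and a free hydroxyl at C7 and is fused to pyranone ring B (O1, C2, C3, C4); C3 is joined through an ether oxygen to ring C, a phenol whose methyl propanoate chain stands ortho to the free hydroxyl and para to the ether oxygen. The molecule has no stereocentre, so there is nothing for one centre to control in another; the only stereochemical matter is the geometry of the C3=C4 double bond before ring B exists, because only the isomer with C4a and the C2 carbonyl on the same side can lactonise. The main task is to tell five aryl oxygens apart: on ring A one becomes the lactone oxygen O1, one a methyl ether and one a free phenol, and on ring C one is the diaryl ether and one a free phenol. The ether at C3 lies on an enol-type carbon, which SNAr or Ullmann coupling serves poorly, so it is better made before ring B is closed. Three groups dislike rough treatment: the ring B lactone opens in hydroxide, the ring C hydroxy ester closes to a dihydrocoumarin under acid or heat when no methanol is present, and the electron-rich phenols are easily oxidised. The feature that opens the structure is the pattern of ring A: C8a (bearing O1) and C6 (bearing the methoxy group) are para and the C7 oxygen is next to C6. This is the 4-methoxyphenol pattern that a methoxycarbene carbon, an alkyne and a carbonyl ligand give on chromium, with C4a left to carry the C4=C3–C2 ester arm from which ring B closes.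

## Retrosynthesis

**17 from 16.** The methyl ester and the neighbouring hydroxyl of ring C are joined retrosynthetically to the saturated aryl lactone of 16. This single ring masks both functions without a separate protecting group, and it comes from a coumarin (1) in which the two oxygens of ring C are already different. The forward step is an alcoholysis that must open the saturated lactone and spare the conjugated lactone of ring B, which acid catalysis should secure.

**16 from 15.** The C7 hydroxyl is covered as a tert-butyl ether. A tert-butyl group tolerates organolithium, fluoride and heat, and leaves with anhydrous acid that touches neither lactone nor the C6 methyl ether. A benzyl group would not survive lithiation next to oxygen, and an ethyl group could not be told from the C6 methyl group at the end.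

**15 from 13 and 8 (through 14).** Three bonds of ring A are cut (C5–C6, C4a–C8a, C8–C8a) together with O1–C2 of ring B. Classical coumarin syntheses would start from a trioxygenated salicylaldehyde whose three oxygens must be differentiated by protecting groups. Here the C6 oxygen comes from the carbene methoxy group of 13, the C7 oxygen from its vinyl ether, and O1 from a carbonyl ligand, so they are distinct by origin. The precursors contain no ring A at all: 8 is an acyclic enyne ester and 13 a four-carbon carbene complex. The forward reaction must place the enoate arm next to the new hydroxyl, must take the phenol-forming path, and needs the alkyne-derived carbon and the ester cis on the double bond of 8 so that 14 lactonises.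

**8 from 7, and 7 from 5 and 6.** The C3=C4 double bond is cut by olefination and the alkyne terminus is capped with silicon. An olefination fixes the geometry in the bond-forming step, which a coupling on a β-haloacrylate would not do more reliably. Because the ordinary phosphonate would put the alkyne trans to the ester, the trifluoroethyl phosphonate 5 is chosen for kinetic, cis-to-ester selectivity. The forward steps need an aldehyde that does not polymerise (hence silylated 6) and a desilylation that spares the aryl lactone.

**5 from 2 and 4; 4 from 3; 2 from 1.** The bond between the ring C oxygen and the future C3 is cut. A carbenoid O–H insertion makes this hindered α-aryloxy phosphonoacetate under neutral conditions, where displacement on an α-halo phosphonoacetate would need base and risk the lactone. Diazo compound 4 is one diazo transfer from commercial 3, and phenol 2 is one hydrogenation from commercial 1, which puts the whole of ring C in place at the start.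

**13 from 9 and 10.** The bond between the carbene carbon and the vinyl carbon and the O–methyl bond are cut. This is the Fischer route: the α-lithiated vinyl ether 11 adds to a carbonyl ligand of 10 and the acylchromate 12 is O-methylated.

## Roads not taken

**Alternative 1:** Ring C is built last by cutting C1'–C6'. Mild acid would free the C6' aldehyde of the open-chain keto acetal A2 (methyl (E)-7-{[7-(benzyloxy)-6-methoxy-2-oxo-2H-chromen-3-yl]oxy}-9,9-dimethoxy-5-oxonon-7-enoate). The ketone α-carbon C1' would add to it, and dehydration and tautomerisation would give the 7-O-benzyl ether of the target, A1; hydrogenolysis would finish.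
- Merits: ring C is born with its free hydroxyl and methyl ester in place, so no lactone has to be opened; the end-game is a neutral hydrogenolysis; no stoichiometric metal is used. In these respects it is better than the chosen plan.
- Weak points: after unmasking, the C4' enol ether of A2 is a β-aryloxy enal, an acetal-like function. The acid needed for the aldol can hydrolyse it or trigger addition–elimination that expels the coumarin oxygen, so the diaryl ether is at risk in the key step itself. The doubly activated C3' methylene invites intermolecular condensation. A2 needs a defined C4'=C5' geometry and a differentiated 1,5-dicarbonyl chain, so its synthesis is at least as long as the fragments used here.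
- Against it the chosen plan sets a diaryl ether formed early on a robust phenol and never exposed again, and a convergent union of two small fragments.

**Alternative 2:** Only O1–C8a is cut. The (Z)-2-aryloxycinnamic acid A4 ((Z)-3-(4-acetoxy-3-methoxyphenyl)-2-[(2-oxochroman-7-yl)oxy]prop-2-enoic acid) would be isomerised by a flavin photocatalyst under blue light and oxygen. Oxidation would then let the carboxylate oxygen bond to the ring carbon para to the methoxy group, giving the coumarin acetate A3; one acidic methanolysis would remove the acetate and open the ring C lactone.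
- Merits: it is the shortest road, roughly six steps against nine. It needs only the ordinary, ester-trans olefination because the photocatalyst sets the geometry, and it uses no stoichiometric metal. In step economy it is clearly better.
- Weak points: the site of C–O bond formation rests on C–H selectivity between two ortho positions. The electron-rich ring C and the enol ether double bond are also open to oxidation by the excited catalyst. The α-aryloxy group changes the photophysics of the cinnamate in a way that is not known. The free acid A4 must be released without opening its own aryl lactone and aryl acetate.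
- Against it the chosen plan sets an O1 oxygen that arrives as part of the ring construction, at a position fixed by connectivity, and the absence of any oxidant near the electron-rich diaryl ether.

**Alternative 3:** Ring C is cut at C2'–C3' and C1'–C6'. The 4-(coumarinyloxy)-2-pyranone A6 would undergo (4+2) cycloaddition with the siloxyalkyne A7 (tert-butyl 5-[(triisopropylsilyl)oxy]pent-4-ynoate). Decarboxylative retro-(4+2) opening of the bridged lactone would then give the fully protected arene A5.
- Merits: it is convergent, the polarity of the two partners fixes the substitution pattern of ring C, there is no alkene geometry to control, and no chromium is needed. In these points it is as good as or better than the chosen plan.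
- Weak points: both partners are electron-rich, so the cycloaddition would need forcing conditions under which siloxyalkynes rearrange or dimerise. The end-game needs desilylation, debenzylation and exchange of the tert-butyl ester for a methyl ester, during which the free acid next to a free phenol tends to lactonise.
- Against it the chosen plan sets a two-step end-game, made possible by masking the ring C hydroxyl and carboxyl together as one lactone, and a ring C that never has to be built.

Key step: step 7

Remark: 17 is achiral; phosphonate 5 is formed and used as the racemate, and its one stereocentre is removed in step 4. Compounds 1, 3, 6, 9 and 10 are bought.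

## Route

Step 1
Reactants: 1 umbelliferone (7-hydroxy-2H-chromen-2-one)
Product: 2 7-hydroxychroman-2-one
Conditions: H2 (3 atm), 10% Pd/C, AcOH, 50 °C
Reagents that add atoms: none
Why: Catalytic hydrogenation of the conjugated C3=C4 bond of a coumarin over palladium on carbon is standard; acetic acid is used instead of an alcohol so that the saturated lactone is not transesterified.

Step 2
Reactants: 3 methyl bis(2,2,2-trifluoroethyl)phosphonoacetate
Product: 4 methyl 2-[bis(2,2,2-trifluoroethoxy)phosphoryl]-2-diazoacetate
Conditions: p-ABSA, DBU, MeCN, 0 °C → rt
Reagents that add atoms: 4-acetamidobenzenesulfonyl azide (p-ABSA), CC(=O)Nc1ccc(cc1)S(=O)(=O)N=[N+]=[N-]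
Why: Regitz diazo transfer to an activated methylene; the trifluoroethyl esters make the phosphonoacetate acidic enough for an amidine base, which avoids nucleophilic exchange at phosphorus.

Step 3
Reactants: 2 7-hydroxychroman-2-one; 4 methyl 2-[bis(2,2,2-trifluoroethoxy)phosphoryl]-2-diazoacetate
Product: 5 methyl 2-[bis(2,2,2-trifluoroethoxy)phosphoryl]-2-[(2-oxochroman-7-yl)oxy]acetate (racemic)
Conditions: Rh2(OAc)4 (2 mol %), ClCH2CH2Cl, 80 °C
Reagents that add atoms: none
Why: Rh2(OAc)4-catalysed carbenoid O–H insertion of a diazophosphonoacetate into a phenol; the acceptor-substituted carbenoid prefers the O–H bond over the arene, the conditions are neutral for the lactone, and the new stereocentre is racemic and disappears in step 4.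

Step 4
Reactants: 5 methyl 2-[bis(2,2,2-trifluoroethoxy)phosphoryl]-2-[(2-oxochroman-7-yl)oxy]acetate; 6 3-(trimethylsilyl)propynal
Product: 7 methyl (E)-2-[(2-oxochroman-7-yl)oxy]-5-(trimethylsilyl)pent-2-en-4-ynoate
Conditions: KN(SiMe3)2, 18-crown-6, THF, −78 °C
Reagents that add atoms: none
Why: Still–Gennari olefination: the trifluoroethyl phosphonate anion adds irreversibly and the oxaphosphetane collapses fast, so the kinetic alkene with the aldehyde residue cis to the ester should prevail; because the aryloxy group outranks the ester, this isomer has the descriptor E. The phosphonate is far more acidic than the lactone α-hydrogens, so one equivalent of base at −78 °C should leave the lactone alone.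

Step 5
Reactants: 7 methyl (E)-2-[(2-oxochroman-7-yl)oxy]-5-(trimethylsilyl)pent-2-en-4-ynoate
Product: 8 methyl (E)-2-[(2-oxochroman-7-yl)oxy]pent-2-en-4-ynoate
Conditions: Bu4NF, AcOH, THF, −20 °C
Reagents that add atoms: none
Why: Fluoride-induced protodesilylation of an alkynylsilane; acetic acid buffers the medium so that the aryl lactone is not opened and the enoate geometry is kept, which is why K2CO3 in methanol is avoided.

Step 6
Reactants: 9 tert-butyl vinyl ether; 10 chromium hexacarbonyl, Cr(CO)6
Product: 13 pentacarbonyl[(1-tert-butoxyvinyl)(methoxy)carbene]chromium, via 1-(tert-butoxy)vinyllithium 11 (not isolated), via lithium [2-(tert-butoxy)acryloyl]pentacarbonylchromate 12 (not isolated)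
Conditions: t-BuLi, THF, −78 → 0 °C; Cr(CO)6, Et2O, 0 °C → rt; then MeOTf, CH2Cl2, 0 °C
Reagents that add atoms: methyl trifluoromethanesulfonate, COS(=O)(=O)C(F)(F)F
Why: Fischer carbene synthesis: alkyl vinyl ethers are lithiated next to oxygen by t-BuLi, the vinyllithium adds to a carbonyl ligand of Cr(CO)6, and the acylchromate oxygen is methylated by the hard electrophile; cyclic 1-alkoxyvinyl complexes are made in the same way.

Step 7
Reactants: 13 pentacarbonyl[(1-tert-butoxyvinyl)(methoxy)carbene]chromium; 8 methyl (E)-2-[(2-oxochroman-7-yl)oxy]pent-2-en-4-ynoate
Product: 15 7-(tert-butoxy)-6-methoxy-3-[(2-oxochroman-7-yl)oxy]-2H-chromen-2-one, via (E)-hydroxycinnamate ester 14 (not isolated)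
Conditions: THF, 55 °C; then air, daylight, rt; then toluene, 80 °C
Reagents that add atoms: none
Why: Dötz benzannulation with lactonisation: thermal loss of one CO ligand from 13 lets the terminal alkyne of 8 coordinate and insert into the chromium–carbon double bond, its unsubstituted carbon bonding to the carbene carbon (C5–C6). CO insertion into the resulting vinylcarbene gives a chromium-bound dienylketene (C4a–C8a), whose 6π electrocyclisation forms C8–C8a and, after tautomerisation, the phenol of ring A. The closest known reaction type is the benzannulation of alkenyl(methoxy)carbene chromium complexes with terminal alkynes and conjugated enynes to 4-methoxyphenols, which cyclic 1-alkoxyvinyl complexes also undergo. Ring A therefore closes by electrocyclisation of the dienylketene (a formal 3+2+1 assembly), and ring B closes by 6-exo-trig acyl substitution of the C8a hydroxyl of 14 on the cis methyl ester with loss of methanol, once air and light have released the arene from chromium. No stereocentre is formed. The step needs the enoate arm next to the new hydroxyl, which the steric preference of terminal alkynes secures; it needs phenol formation over cyclopentannulation or furan formation, which alkenyl complexes in THF favour; and it needs the E geometry of 8, which step 4 sets and the neutral conditions do not disturb. The carbene methoxy group ends at C6, the vinyl ether oxygen at C7 and the oxygen of the inserted CO at O1.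

Step 8
Reactants: 15 7-(tert-butoxy)-6-methoxy-3-[(2-oxochroman-7-yl)oxy]-2H-chromen-2-one
Product: 16 7-hydroxy-6-methoxy-3-[(2-oxochroman-7-yl)oxy]-2H-chromen-2-one
Conditions: CF3CO2H, CH2Cl2, 0 °C → rt
Reagents that add atoms: none
Why: Acidolysis of an aryl tert-butyl ether with loss of the tert-butyl cation as isobutene; anhydrous acid should leave both lactones, the methyl ether and the diaryl ether untouched.

Step 9
Reactants: 16 7-hydroxy-6-methoxy-3-[(2-oxochroman-7-yl)oxy]-2H-chromen-2-one
Product: 17 methyl 3-{2-hydroxy-4-[(7-hydroxy-6-methoxy-2-oxo-2H-chromen-3-yl)oxy]phenyl}propanoate (CNP0259806.0)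
Conditions: MeOH, H2SO4 (cat.), rt → 50 °C; NaHCO3 before concentration
Reagents that add atoms: methanol, CO
Why: Acid-catalysed methanolysis (transesterification) of the saturated aryl lactone; the ester of a 3,4-dihydrocoumarin is far more reactive than the conjugated lactone of ring B, which is stable to acid, and the excess of methanol keeps the hydroxy ester open.

## Compound list

1 | umbelliferone (7-hydroxy-2H-chromen-2-one) | O=c1ccc2ccc(O)cc2o1 | starting material
2 | 7-hydroxychroman-2-one | O=C1CCc2ccc(O)cc2O1 | intermediate
3 | methyl bis(2,2,2-trifluoroethyl)phosphonoacetate | COC(=O)CP(=O)(OCC(F)(F)F)OCC(F)(F)F | starting material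
4 | methyl 2-[bis(2,2,2-trifluoroethoxy)phosphoryl]-2-diazoacetate | COC(=O)C(=[N+]=[N-])P(=O)(OCC(F)(F)F)OCC(F)(F)F | intermediate
5 | methyl 2-[bis(2,2,2-trifluoroethoxy)phosphoryl]-2-[(2-oxochroman-7-yl)oxy]acetate (racemic) | COC(=O)C(Oc1ccc2CCC(=O)Oc2c1)P(=O)(OCC(F)(F)F)OCC(F)(F)F | intermediate
6 | 3-(trimethylsilyl)propynal | C[Si](C)(C)C#CC=O | starting material
7 | methyl (E)-2-[(2-oxochroman-7-yl)oxy]-5-(trimethylsilyl)pent-2-en-4-ynoate | C[Si](C)(C)C#C/C=C(/Oc1ccc2CCC(=O)Oc2c1)C(=O)OC | intermediate
8 | methyl (E)-2-[(2-oxochroman-7-yl)oxy]pent-2-en-4-ynoate | C#C/C=C(/Oc1ccc2CCC(=O)Oc2c1)C(=O)OC | intermediate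
9 | tert-butyl vinyl ether | C=COC(C)(C)C | starting material
10 | chromium hexacarbonyl, Cr(CO)6 | O=C=[Cr](=C=O)(=C=O)(=C=O)(=C=O)=C=O | starting material
11 | 1-(tert-butoxy)vinyllithium | [Li]C(=C)OC(C)(C)C | intermediate
12 | lithium [2-(tert-butoxy)acryloyl]pentacarbonylchromate | [Li+].[O-]C(C(=C)OC(C)(C)C)=[Cr](=C=O)(=C=O)(=C=O)(=C=O)=C=O | intermediate
13 | pentacarbonyl[(1-tert-butoxyvinyl)(methoxy)carbene]chromium | COC(C(=C)OC(C)(C)C)=[Cr](=C=O)(=C=O)(=C=O)(=C=O)=C=O | intermediate
14 | methyl (E)-3-[4-(tert-butoxy)-2-hydroxy-5-methoxyphenyl]-2-[(2-oxochroman-7-yl)oxy]prop-2-enoate | COc1cc(/C=C(/Oc2ccc3CCC(=O)Oc3c2)C(=O)OC)c(O)cc1OC(C)(C)C | intermediate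
15 | 7-(tert-butoxy)-6-methoxy-3-[(2-oxochroman-7-yl)oxy]-2H-chromen-2-one | COc1cc2cc(Oc3ccc4CCC(=O)Oc4c3)c(=O)oc2cc1OC(C)(C)C | intermediate
16 | 7-hydroxy-6-methoxy-3-[(2-oxochroman-7-yl)oxy]-2H-chromen-2-one | COc1cc2cc(Oc3ccc4CCC(=O)Oc4c3)c(=O)oc2cc1O | intermediate
17 | methyl 3-{2-hydroxy-4-[(7-hydroxy-6-methoxy-2-oxo-2H-chromen-3-yl)oxy]phenyl}propanoate | COC(=O)CCc1ccc(Oc2cc3cc(OC)c(O)cc3oc2=O)cc1O | target

## Step count and risks

Total: 9 steps. Longest linear sequence: 7 steps (steps 1, 3, 4, 5, 7, 8 and 9 from umbelliferone; the branch from 3 through step 2 is equally long).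

**Step 7 (key step).** The enyne is conjugated to an acceptor, so alkyne insertion may be slow or unselective. The vinylcarbene or vinylketene intermediate may be diverted into cyclopentannulation, furan formation or oligomerisation of the enyne, and the hydroquinone monoether may be oxidised while chromium is removed. The fallback gives up the carbene assembly for a Perkin-type condensation. It sets out from 2, which is O-alkylated with tert-butyl bromoacetate (K2CO3, acetone) to tert-butyl 2-[(2-oxochroman-7-yl)oxy]acetate F1. CF3CO2H in CH2Cl2 frees 2-[(2-oxochroman-7-yl)oxy]acetic acid F2. Perkin–Oglialoro condensation of F2 with 2,4-dihydroxy-5-methoxybenzaldehyde (Ac2O, Et3N, 110 °C) should give 6-methoxy-2-oxo-3-[(2-oxochroman-7-yl)oxy]-2H-chromen-7-yl acetate F3 (the same structure as A3). Acidic methanol as in step 9 then removes the acetate and opens the ring C lactone, so the sequence comes back at 17.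

**Step 4.** The kinetic cis (alkyne to ester) selectivity may erode, because the thermodynamically preferred isomer of a 2-aryloxy enoate is the other one and the ynal is small. The fallback sets the geometry after ring A is built. It sets out from 5; whatever methyl (Z)-2-[(2-oxochroman-7-yl)oxy]-5-(trimethylsilyl)pent-2-en-4-ynoate F4 forms is desilylated as in step 5 to methyl (Z)-2-[(2-oxochroman-7-yl)oxy]pent-2-en-4-ynoate F5. Benzannulation of F5 with 13 as in step 7 gives the uncyclised methyl (Z)-3-[4-(tert-butoxy)-2-hydroxy-5-methoxyphenyl]-2-[(2-oxochroman-7-yl)oxy]prop-2-enoate F6. Irradiation at 365 nm in dilute MeCN, the known photoisomerisation of trans-2-hydroxycinnamates to coumarins, should turn F6 into 14, which lactonises, so the sequence comes back at 15.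

**Step 6.** Lithiation of the hindered vinyl ether may be incomplete, and the tert-butyl enol ether of 13 may lose isobutene under the acid traces of methylation or chromatography. The fallback changes the C7 protecting group and the way it is removed. It sets out from 10 and isopropyl vinyl ether, which under the conditions of step 6 should give pentacarbonyl[(1-isopropoxyvinyl)(methoxy)carbene]chromium F7. Benzannulation of F7 with 8 as in step 7 gives 7-isopropoxy-6-methoxy-3-[(2-oxochroman-7-yl)oxy]-2H-chromen-2-one F8. BCl3 (CH2Cl2, −78 → 0 °C) cleaves the aryl isopropyl ether in the presence of the aryl methyl ether, so the sequence comes back at 16.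

**Step 5.** Fluoride or acetate may add to the enynoate in conjugate fashion and scramble the double-bond geometry, or the aryl lactone may be partly opened. The fallback avoids the silyl group. It sets out from 5, which is olefinated under the conditions of step 4 with propynal F9, freshly made from prop-2-yn-1-ol with MnO2 in CH2Cl2, so the sequence comes back at 8.

## Further compounds

F1 | step 7 | tert-butyl 2-[(2-oxochroman-7-yl)oxy]acetate | CC(C)(C)OC(=O)COc1ccc2CCC(=O)Oc2c1
F2 | step 7 | 2-[(2-oxochroman-7-yl)oxy]acetic acid | OC(=O)COc1ccc2CCC(=O)Oc2c1
F3 | step 7 | 6-methoxy-2-oxo-3-[(2-oxochroman-7-yl)oxy]-2H-chromen-7-yl acetate | COc1cc2cc(Oc3ccc4CCC(=O)Oc4c3)c(=O)oc2cc1OC(C)=O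
F4 | step 4 | methyl (Z)-2-[(2-oxochroman-7-yl)oxy]-5-(trimethylsilyl)pent-2-en-4-ynoate | C[Si](C)(C)C#C/C=C(\Oc1ccc2CCC(=O)Oc2c1)C(=O)OC
F5 | step 4 | methyl (Z)-2-[(2-oxochroman-7-yl)oxy]pent-2-en-4-ynoate | C#C/C=C(\Oc1ccc2CCC(=O)Oc2c1)C(=O)OC
F6 | step 4 | methyl (Z)-3-[4-(tert-butoxy)-2-hydroxy-5-methoxyphenyl]-2-[(2-oxochroman-7-yl)oxy]prop-2-enoate | COc1cc(/C=C(\Oc2ccc3CCC(=O)Oc3c2)C(=O)OC)c(O)cc1OC(C)(C)C
F7 | step 6 | pentacarbonyl[(1-isopropoxyvinyl)(methoxy)carbene]chromium | COC(C(=C)OC(C)C)=[Cr](=C=O)(=C=O)(=C=O)(=C=O)=C=O
F8 | step 6 | 7-isopropoxy-6-methoxy-3-[(2-oxochroman-7-yl)oxy]-2H-chromen-2-one | COc1cc2cc(Oc3ccc4CCC(=O)Oc4c3)c(=O)oc2cc1OC(C)C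
F9 | step 5 | propynal | C#CC=O
A1 | alternative 1 | methyl 3-[4-({7-(benzyloxy)-6-methoxy-2-oxo-2H-chromen-3-yl}oxy)-2-hydroxyphenyl]propanoate | COC(=O)CCc1ccc(Oc2cc3cc(OC)c(OCc4ccccc4)cc3oc2=O)cc1O
A2 | alternative 1 | methyl (E)-7-{[7-(benzyloxy)-6-methoxy-2-oxo-2H-chromen-3-yl]oxy}-9,9-dimethoxy-5-oxonon-7-enoate | COC(=O)CCCC(=O)C/C(Oc1cc2cc(OC)c(OCc3ccccc3)cc2oc1=O)=C\C(OC)OC
A3 | alternative 2 | 6-methoxy-2-oxo-3-[(2-oxochroman-7-yl)oxy]-2H-chromen-7-yl acetate | COc1cc2cc(Oc3ccc4CCC(=O)Oc4c3)c(=O)oc2cc1OC(C)=O
A4 | alternative 2 | (Z)-3-(4-acetoxy-3-methoxyphenyl)-2-[(2-oxochroman-7-yl)oxy]prop-2-enoic acid | COc1cc(/C=C(\Oc2ccc3CCC(=O)Oc3c2)C(=O)O)ccc1OC(C)=O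
A5 | alternative 3 | tert-butyl 3-[4-({7-(benzyloxy)-6-methoxy-2-oxo-2H-chromen-3-yl}oxy)-2-[(triisopropylsilyl)oxy]phenyl]propanoate | COc1cc2cc(Oc3ccc(CCC(=O)OC(C)(C)C)c(O[Si](C(C)C)(C(C)C)C(C)C)c3)c(=O)oc2cc1OCc1ccccc1
A6 | alternative 3 | 4-{[7-(benzyloxy)-6-methoxy-2-oxo-2H-chromen-3-yl]oxy}-2H-pyran-2-one | O=c1cc(Oc2cc3cc(OC)c(OCc4ccccc4)cc3oc2=O)cco1
A7 | alternative 3 | tert-butyl 5-[(triisopropylsilyl)oxy]pent-4-ynoate | CC(C)(C)OC(=O)CCC#CO[Si](C(C)C)(C(C)C)C(C)C
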